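## Analysis of the target

Compound 25 is a C30 bicyclic triterpenoid built on a trans-fused decalin. In drimane/labdane numbering, ring A is C1–C5 plus C10, ring B is C5–C10, and C11 on C9 carries an all-E farnesyl unit, so the chain runs C11–C12 and then through three trisubstituted alkenes. Ring A holds the C3 ketone beside the C4 gem-dimethyl group. Ring B holds all four stereocentres in a row: C5 (H α), C10 (methyl β), C9 (H α, chain β) and C8 (hydroxyl α, methyl β), that is (5R,8R,9R,10S). Their relationship is the normal labdane one: trans ring fusion, the C10 methyl and the C9 chain cis, and the C8 oxygen on the opposite face.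

The tertiary C8 alcohol dehydrates easily and the polyene chain tolerates neither acid, electrophilic oxidants nor hydrogenation, so all work on the rings has to be finished before the chain is attached. The difficulty lies in the crowded C4–C5–C10 array (two quaternary carbons flanking the ring fusion), the fully substituted carbinol C8, and the absence of any stereocentre outside ring B. The strategy rests on one feature: C8 bears a methyl group and an oxygen and sits 1,4 to C5 across ring B. If that oxygen is drawn as a bridge from C8 to C5, then C5–C6–C7–C8 are the ring carbons of a 2-methylfuran and C9=C10 is a dienophile; C3, kept as a protected carbinol, becomes the temporary control element.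

## Retrosynthetic reasoning

**C3 carbonyl (25 ⇒ 24 ⇒ 23).** No skeletal bond is cut. The ketone is traced back to the 3β-alcohol 24 and that to silyl ether 23. Carrying C3 as a protected carbinol keeps it inert through the organolithium and electron-transfer steps and lets the same centre steer the cycloaddition earlier. The forward steps must free a hindered secondary alcohol and oxidise it beside a tertiary alcohol and three alkenes.

**C11–C12 (23 ⇒ 22 ⇒ 19 + 20).** The chain is cut between C11 and C12. This is the one sp3–sp3 bond next to an allylic carbon, so all three E alkenes stay inside the commercial bromide 20, and C11 can serve as a sulfone-stabilised carbanion. A cut further out would demand stereoselective construction of a trisubstituted alkene. The forward reaction must alkylate at the primary allylic carbon without transposition; the sulfone is then removed reductively (22 ⇒ 23).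

**C11–S (19 ⇒ 18 ⇒ 17).** The sulfone comes from the primary alcohol of diol 17 by way of sulfide 18. The forward steps must distinguish the primary C11 hydroxyl from the tertiary C8 hydroxyl and must be run while no alkene is present.

**C5–H (17 ⇒ 16).** The C5–H and C6–H bonds are removed to give the C5=C6 alkene of 16. The β face of that alkene is screened by the axial methyl groups on C4, C8 and C10, so hydrogen should enter from the α face and set the trans ring fusion.

**C5–O bridge (16 ⇒ 15).** Reconnecting the C8 oxygen to C5 and moving the alkene to C6=C7 gives the oxygen-bridged alcohol 15. The forward step must break C5–O and not C8–O, and must place hydrogen on C7. A hydrometalation–elimination sequence would be expected to put the metal on the less hindered C7 and then expel the oxygen from C8, which is the wrong regiochemistry. An electron-transfer cleavage is governed instead by release of strain at the more congested C5 and by formation of the less hindered alkoxide at C8, so it is the method chosen.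

**C11 oxidation level (15 ⇒ 14).** The alcohol is traced to ester 14. Reducing the ester first removes the acidity at C9, which would otherwise allow β-elimination of the C8 oxygen, and takes away the activation that makes the cycloaddition reversible.

**C5–C10 and C8–C9 (14 ⇒ 13).** Both bonds are cut at once in a retro-[4+2] step. This opens rings A and B together, removes all four ring stereocentres and leaves the acyclic furan enoate 13 with the single stereocentre C3. The forward step must control the face of addition, the orientation of the tether and the position of an equilibrium.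

**C9=C10 and the C3 protecting group (13 ⇒ 12 ⇒ 11 ⇒ 10).** The enoate is cut at its double bond to methyl ketone 12, which is unmasked from ketal 11, itself the silyl ether of alcohol 10. The olefination must give the E isomer, because the alkene geometry becomes the C9/C10 relationship.

**C3 stereocentre and C2–C3 (10 ⇒ 9 ⇒ 8 ⇒ 5 + 6).** The carbinol is traced to ketone 9, where a tertiary and a primary alkyl group flank the carbonyl and give a catalyst-controlled reduction a clear large/small distinction. Ketone 9 comes from racemic alcohol 8, and 8 from aldehyde 5 and bromide 6 through Grignard reagent 7.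

**C4–furan bond (5 ⇒ 4 ⇒ 1 + 2).** Aldehyde 5 comes from ester 4. The quaternary carbon of 4 is cut at its bond to the furan, giving bromo ester 1 (as zinc enolate 3) and bromofuran 2. A cross-coupling forms this hindered bond without strong base and without the regiochemical problems of alkylating a furan with a tertiary electrophile.

## Alternatives that were turned down

**Alternative 1:** Ring A is removed last by cutting C1–C10 and C4–C5. In the forward direction a ring B ketone A2 (C5 carbonyl, C10 methyl, C9 vinyl, C8 silyl ether) would undergo a base-mediated Robinson annulation with pent-1-en-3-one A3 to give the bicyclic 4-methyl-4-en-3-one A1.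
- For it: the annulation is dependable chemistry; the more substituted enolate reacts at C10; the acceptor should approach anti to the C9 vinyl group, which gives the correct C9/C10 relationship; the C3 carbonyl arrives at the right oxidation level.
- Against it: A2 already contains C8 and C9, one of them a fully substituted carbinol, and needs its own asymmetric synthesis. A1 still lacks one C4 methyl and the C5 hydrogen, which calls for a reductive methylation. The vinyl group supplies only C11–C12, so the chain cannot come from commercial farnesyl bromide; a stereodefined alkenyl partner one carbon shorter would have to be made. The early ketone must be masked through the chain-building steps.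
- Comparison: on reliability of the ring-forming step this alternative is stronger. The chosen route offers instead both rings and all four ring stereocentres in one step from a precursor with a single stereocentre, and direct use of the commercial C15 bromide.

**Alternative 2:** Only the C8–C9 bond of ring B is cut. A ring A keto enoate A5 (methyl ketone on a two-carbon arm from C5, E-enoate on C10) would be treated with a divalent samarium reductant. The C8 ketyl adds to C9 in a 6-exo closure and gives hydroxy ester A4.
- For it: the tertiary alcohol and C9 are formed in one radical step, usually with the new hydroxyl anti to the ester arm as required. There is no oxygen bridge to open and no alkene to reduce, so the end-game is shorter. On that point it is stronger.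
- Against it: the hard part of the molecule is moved into the precursor. A5 carries C3, C5 and the quaternary C10 with defined relative and absolute configuration. The product ends at C12 as an ester, one carbon away from a convenient coupling site, so the chain would need an sp3–sp2 coupling with a purpose-made alkenyl fragment. A stoichiometric lanthanide reductant with a toxic cosolvent is also needed.
- Comparison: the chosen route builds the C5/C10 array in the same step that forms the C8–O and C9 centres, and pays for this with two extra steps to open the bridge and saturate C5=C6.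

**Alternative 3:** Ring B is cut at C7–C8 and C9–C10. An enantiopure ring A diene A7 (C10=C5 in the ring, vinyl group C6=C7 on C5, silyl ether at C3) and methyl but-2-ynoate A8 would be heated together to give diene ester A6 with the quaternary C10.
- For it: it is the most convergent plan, both pieces are simple, and the expected orientation (the unsubstituted diene terminus C7 bonding to the β-carbon of the ynoate) is the one required. On convergence and simplicity of the building blocks it is stronger.
- Against it: the quaternary centre must form intermolecularly at a tetrasubstituted diene terminus whose s-cis conformer is strained by the neighbouring gem-dimethyl group. The face of attack at C10 is controlled only by the remote C3 substituent. A6 contains none of C5, C8 or C9; a tetrasubstituted enoate carbon would have to be hydrated with α selectivity, C9 protonated and C5=C6 reduced.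
- Comparison: the chosen cycloaddition is intramolecular, so the tether fixes orientation and face, and its product already holds the C8 oxygen, C9 and C10 in the correct relationship.

Key step: step 9

Remark: 2-bromo-5-methylfuran (2) is assumed to be a commercial, stabilised reagent. Positions and α/β descriptors in the names below follow drimane numbering (C11 on C9; methyl groups on C4, C4, C8 and C10).

## Route

Step 1
Reactants: 1 ethyl 2-bromo-2-methylpropanoate; 2 2-bromo-5-methylfuran
Product: 4 ethyl 2-methyl-2-(5-methylfuran-2-yl)propanoate, via zinc enolate 3 (not isolated)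
Conditions: Zn dust (TMSCl-activated), THF, 25 °C; then 2, Pd(dba)2 (2 mol%), P(t-Bu)3 (2 mol%), THF, 25→50 °C
Reagents that add atoms: none
Why: Zinc insertion gives the Reformatsky reagent 3, which couples with the heteroaryl bromide in a palladium-catalysed α-arylation of a zinc ester enolate (Negishi type). The bulky phosphine favours reductive elimination at the quaternary carbon, and no strong base touches the furan.

Step 2
Reactants: 4 ethyl 2-methyl-2-(5-methylfuran-2-yl)propanoate
Product: 5 2-methyl-2-(5-methylfuran-2-yl)propanal
Conditions: i-Bu2AlH (1.1 equiv), CH2Cl2, −78 °C; MeOH, then aq. Rochelle salt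
Reagents that add atoms: none
Why: Partial hydride reduction of an ester; the aluminium hemiacetal of this α-quaternary ester should persist at −78 °C and collapse to the aldehyde only on work-up. The aldehyde cannot enolise.

Step 3
Reactants: 5 2-methyl-2-(5-methylfuran-2-yl)propanal; 6 2-(2-bromoethyl)-2-methyl-1,3-dioxolane
Product: 8 rac-2-methyl-2-(5-methylfuran-2-yl)-5-(2-methyl-1,3-dioxolan-2-yl)pentan-3-ol, via Grignard reagent 7 (not isolated)
Conditions: 6, Mg, THF, 20–25 °C; then 5, THF, 0 °C; aq. NH4Cl
Reagents that add atoms: none
Why: Grignard addition to a non-enolisable aldehyde forms the C2–C3 bond. The ketal Grignard reagent is kept at or below room temperature, where it is stable; the new carbinol centre is racemic and is erased in the next step.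

Step 4
Reactants: 8 rac-2-methyl-2-(5-methylfuran-2-yl)-5-(2-methyl-1,3-dioxolan-2-yl)pentan-3-ol
Product: 9 2-methyl-2-(5-methylfuran-2-yl)-5-(2-methyl-1,3-dioxolan-2-yl)pentan-3-one
Conditions: Dess–Martin periodinane, NaHCO3, CH2Cl2, 0 °C→rt
Reagents that add atoms: none
Why: Dess–Martin oxidation of a secondary alcohol under buffered, near-neutral conditions, which the ketal and the dialkylfuran should tolerate.

Step 5
Reactants: 9 2-methyl-2-(5-methylfuran-2-yl)-5-(2-methyl-1,3-dioxolan-2-yl)pentan-3-one
Product: 10 (3S)-2-methyl-2-(5-methylfuran-2-yl)-5-(2-methyl-1,3-dioxolan-2-yl)pentan-3-ol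
Conditions: (R)-2-methyl-CBS-oxazaborolidine (0.2 equiv), BH3·SMe2, THF, −20 °C; MeOH
Reagents that add atoms: none
Why: Corey–Bakshi–Shibata reduction; the tertiary furyl-substituted carbon is the large group and the CH2 chain the small one, as in tert-alkyl methyl ketones. With the (R)-catalyst, hydride should be delivered to the face that gives the 3S alcohol, the later 3β-oxygen.

Step 6
Reactants: 10 (3S)-2-methyl-2-(5-methylfuran-2-yl)-5-(2-methyl-1,3-dioxolan-2-yl)pentan-3-ol
Product: 11 tert-butyl{[(3S)-2-methyl-2-(5-methylfuran-2-yl)-5-(2-methyl-1,3-dioxolan-2-yl)pentan-3-yl]oxy}dimethylsilane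
Conditions: TBSOTf, 2,6-lutidine, CH2Cl2, −78→0 °C
Reagents that add atoms: tert-butyldimethylsilyl trifluoromethanesulfonate, CC(C)(C)[Si](C)(C)OS(=O)(=O)C(F)(F)F
Why: Silylation with a silyl triflate is needed for a secondary alcohol next to a quaternary carbon. The base-buffered, cold conditions should leave the ketone-derived dioxolane intact, and the stereocentre is not touched.

Step 7
Reactants: 11 tert-butyl{[(3S)-2-methyl-2-(5-methylfuran-2-yl)-5-(2-methyl-1,3-dioxolan-2-yl)pentan-3-yl]oxy}dimethylsilane
Product: 12 (5S)-5-(tert-butyldimethylsilyloxy)-6-methyl-6-(5-methylfuran-2-yl)heptan-2-one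
Conditions: PPTS, acetone–H2O (10:1), 50 °C
Reagents that add atoms: water, O
Why: Mild acid-catalysed ketal hydrolysis; the hindered secondary silyl ether and the 2,5-dialkylfuran should survive a pyridinium acid.

Step 8
Reactants: 12 (5S)-5-(tert-butyldimethylsilyloxy)-6-methyl-6-(5-methylfuran-2-yl)heptan-2-one
Product: 13 methyl (2E,6S)-6-(tert-butyldimethylsilyloxy)-3,7-dimethyl-7-(5-methylfuran-2-yl)oct-2-enoate
Conditions: (MeO)2P(O)CH2CO2Me, NaH, THF, 0 °C→reflux; chromatography
Reagents that add atoms: trimethyl phosphonoacetate, COC(=O)CP(=O)(OC)OC
Why: Horner–Wadsworth–Emmons olefination of a methyl ketone, which favours the E isomer (ester anti to the longer chain). The minor Z isomer must be removed by chromatography, because the alkene geometry is carried into the C9/C10 relationship.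

Step 9
Reactants: 13 methyl (2E,6S)-6-(tert-butyldimethylsilyloxy)-3,7-dimethyl-7-(5-methylfuran-2-yl)oct-2-enoate
Product: 14 methyl 3β-(tert-butyldimethylsilyloxy)-5α,8α-epoxydrim-6-en-11-oate
Conditions: Me2AlCl (1.5 equiv), CH2Cl2, −78→−40 °C; quench at −78 °C with Et3N/MeOH, then aq. NaHCO3
Reagents that add atoms: none
Why: Me2AlCl binds the ester carbonyl and lowers the LUMO of the C9=C10 enoate, which should add in a concerted, asynchronous [4+2] reaction across the 2,5-positions of the furan (C8 and C5), forming C8–C9 and C5–C10; the closest known reaction type is the alkylaluminium-chloride-promoted intramolecular Diels–Alder reaction of 2-alkylfurans with tethered enones and enoates. Ring A closes through the C5–C10 bond as a six-membered carbocycle with the four-atom tether C4–C3–C2–C1 in a chair, and ring B is the cyclohexene of the cycloadduct itself, closed by both new bonds and spanned by the C5–O–C8 bridge. C5 and C8 are set together because the diene reacts suprafacially, so both C–O bonds lie on one face (α). C10 is set by the tether, which spans C5 and C10 on the side of the oxygen bridge (side arm exo) and so leaves the C10 methyl on the β face. C9 follows from the E geometry of 13: the ester and the C10 methyl are cis on the alkene and stay cis, so C11 is β and H9 is α. The absolute sense comes from C3, because the chair with the silyloxy group equatorial presents one enoate face to the furan while the other face would need that group axial and syn to the furan oxygen. The step therefore needs facial selectivity (from the C3 substituent; the minor diastereomer is separable), the exo-tether mode (from the strain of the alternative) and an equilibrium on the adduct side (helped by the C4 gem-dimethyl group, low temperature and a cold quench).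

Step 10
Reactants: 14 methyl 3β-(tert-butyldimethylsilyloxy)-5α,8α-epoxydrim-6-en-11-oate
Product: 15 3β-(tert-butyldimethylsilyloxy)-5α,8α-epoxydrim-6-en-11-ol
Conditions: i-Bu2AlH (2.5 equiv), CH2Cl2, −78 °C; aq. Rochelle salt
Reagents that add atoms: none
Why: Hydride reduction of the ester to the primary alcohol on the cold, crude adduct. It removes the group that makes the cycloaddition reversible and the C9 acidity that would allow β-elimination of the C8 oxygen; no stereocentre is involved.

Step 11
Reactants: 15 3β-(tert-butyldimethylsilyloxy)-5α,8α-epoxydrim-6-en-11-ol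
Product: 16 3β-(tert-butyldimethylsilyloxy)drim-5-ene-8α,11-diol
Conditions: Li (excess), EtNH2–THF, t-BuOH, −78 °C; NH4Cl
Reagents that add atoms: none
Why: Dissolving-metal reductive cleavage of an allylic C–O bond (Benkeser type), as known for cyclic allylic ethers. Of the two allylic bonds, C5–O should break, because this relieves the congestion at C5 and leaves the less hindered alkoxide on C8. The allyl anion should then be protonated at its less substituted end C7, giving C5=C6; C8 keeps its configuration because its C–O bond is untouched.

Step 12
Reactants: 16 3β-(tert-butyldimethylsilyloxy)drim-5-ene-8α,11-diol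
Product: 17 3β-(tert-butyldimethylsilyloxy)-5α-drimane-8α,11-diol
Conditions: Mn(dpm)3 (10 mol%), PhSiH3, t-BuOOH, i-PrOH, 22 °C
Reagents that add atoms: none
Why: Manganese-catalysed hydrogen-atom-transfer hydrogenation, a radical method suited to hindered trisubstituted alkenes and known to give trans-fused decalins. A hydrogen atom should add to C6, and the tertiary C5 radical should take the second hydrogen on the α face, anti to the axial methyl groups on C4 and C10.

Step 13
Reactants: 17 3β-(tert-butyldimethylsilyloxy)-5α-drimane-8α,11-diol
Product: 18 3β-(tert-butyldimethylsilyloxy)-11-(phenylsulfanyl)-5α-driman-8α-ol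
Conditions: PhSSPh, n-Bu3P, pyridine, 60 °C
Reagents that add atoms: diphenyl disulfide, c1ccccc1SSc1ccccc1
Why: Hata-type thioetherification: the primary alcohol forms an alkoxyphosphonium ion that thiolate displaces in an SN2 reaction. The tertiary C8 alcohol does not react, and because no alkoxide is generated, closure to an oxetane should not compete.

Step 14
Reactants: 18 3β-(tert-butyldimethylsilyloxy)-11-(phenylsulfanyl)-5α-driman-8α-ol
Product: 19 3β-(tert-butyldimethylsilyloxy)-11-(phenylsulfonyl)-5α-driman-8α-ol
Conditions: mCPBA (2.2 equiv), NaHCO3, CH2Cl2, 0 °C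
Reagents that add atoms: 3-chloroperoxybenzoic acid, O=C(OO)c1cccc(Cl)c1
Why: Peracid oxidation of a sulfide to the sulfone. The molecule has no alkene at this stage, and the silyl ether and tertiary alcohol are inert.

Step 15
Reactants: 19 3β-(tert-butyldimethylsilyloxy)-11-(phenylsulfonyl)-5α-driman-8α-ol; 20 (2E,6E)-1-bromo-3,7,11-trimethyldodeca-2,6,10-triene ((2E,6E)-farnesyl bromide)
Product: 22 3β-(tert-butyldimethylsilyloxy)-11-[(2E,6E)-farnesyl]-11-(phenylsulfonyl)-5α-driman-8α-ol (both C11 epimers), via dilithio sulfone 21 (not isolated)
Conditions: n-BuLi (2.2 equiv), THF–DMPU, −78 °C; then 20, −78→−20 °C; aq. NH4Cl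
Reagents that add atoms: none
Why: Alkylation of a sulfone-stabilised carbanion with a primary allylic bromide (Julia-type coupling), which should proceed by SN2 with the E alkenes retained. Two equivalents of base form the C8 alkoxide and the C11 carbanion, and the soft carbanion is the one that alkylates; the configuration of the new C11 centre is irrelevant because the sulfone is removed next.

Step 16
Reactants: 22 3β-(tert-butyldimethylsilyloxy)-11-[(2E,6E)-farnesyl]-11-(phenylsulfonyl)-5α-driman-8α-ol
Product: 23 3β-(tert-butyldimethylsilyloxy)-11-[(2E,6E)-farnesyl]-5α-driman-8α-ol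
Conditions: Na(Hg) (6%), Na2HPO4, MeOH–THF, −20 °C
Reagents that add atoms: none
Why: Reductive desulfonylation by electron transfer; the C–S bond is cleaved and the carbanion protonated. The isolated trisubstituted alkenes are not reduced, and the buffer keeps the medium from becoming strongly basic.

Step 17
Reactants: 23 3β-(tert-butyldimethylsilyloxy)-11-[(2E,6E)-farnesyl]-5α-driman-8α-ol
Product: 24 11-[(2E,6E)-farnesyl]-5α-drimane-3β,8α-diol
Conditions: Bu4NF, THF, 60 °C
Reagents that add atoms: none
Why: Fluoride cleavage of the silyl ether; warming is needed for the hindered position beside the gem-dimethyl group. The tertiary alcohol and the polyene are stable to fluoride.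

Step 18
Reactants: 24 11-[(2E,6E)-farnesyl]-5α-drimane-3β,8α-diol
Product: 25 8α-hydroxy-11-[(2E,6E)-farnesyl]-5α-driman-3-one, (5R,8R,9R,10S) (CNP0158964.2)
Conditions: Dess–Martin periodinane, NaHCO3, CH2Cl2, 0 °C→rt
Reagents that add atoms: none
Why: Dess–Martin oxidation of the secondary C3 alcohol. The tertiary C8 alcohol cannot be oxidised, and the buffered neutral conditions should spare the polyene and avoid dehydration.

## Compound list

1 | ethyl 2-bromo-2-methylpropanoate | CCOC(=O)C(C)(C)Br | starting material
2 | 2-bromo-5-methylfuran | Cc1ccc(Br)o1 | starting material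
3 | bromo(1-ethoxy-2-methyl-1-oxopropan-2-yl)zinc (Reformatsky zinc enolate) | CCOC(=O)C(C)(C)[Zn]Br | intermediate (not isolated)
4 | ethyl 2-methyl-2-(5-methylfuran-2-yl)propanoate | CCOC(=O)C(C)(C)c1ccc(C)o1 | intermediate
5 | 2-methyl-2-(5-methylfuran-2-yl)propanal | O=CC(C)(C)c1ccc(C)o1 | intermediate
6 | 2-(2-bromoethyl)-2-methyl-1,3-dioxolane | CC1(CCBr)OCCO1 | starting material
7 | [2-(2-methyl-1,3-dioxolan-2-yl)ethyl]magnesium bromide | CC1(CC[Mg]Br)OCCO1 | intermediate (not isolated)
8 | rac-2-methyl-2-(5-methylfuran-2-yl)-5-(2-methyl-1,3-dioxolan-2-yl)pentan-3-ol | CC1(CCC(O)C(C)(C)c2ccc(C)o2)OCCO1 | intermediate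
9 | 2-methyl-2-(5-methylfuran-2-yl)-5-(2-methyl-1,3-dioxolan-2-yl)pentan-3-one | CC1(CCC(=O)C(C)(C)c2ccc(C)o2)OCCO1 | intermediate
10 | (3S)-2-methyl-2-(5-methylfuran-2-yl)-5-(2-methyl-1,3-dioxolan-2-yl)pentan-3-ol | CC1(CC[C@H](O)C(C)(C)c2ccc(C)o2)OCCO1 | intermediate
11 | tert-butyl{[(3S)-2-methyl-2-(5-methylfuran-2-yl)-5-(2-methyl-1,3-dioxolan-2-yl)pentan-3-yl]oxy}dimethylsilane | CC1(CC[C@H](O[Si](C)(C)C(C)(C)C)C(C)(C)c2ccc(C)o2)OCCO1 | intermediate
12 | (5S)-5-(tert-butyldimethylsilyloxy)-6-methyl-6-(5-methylfuran-2-yl)heptan-2-one | CC(=O)CC[C@H](O[Si](C)(C)C(C)(C)C)C(C)(C)c1ccc(C)o1 | intermediate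
13 | methyl (2E,6S)-6-(tert-butyldimethylsilyloxy)-3,7-dimethyl-7-(5-methylfuran-2-yl)oct-2-enoate | COC(=O)/C=C(\C)CC[C@H](O[Si](C)(C)C(C)(C)C)C(C)(C)c1ccc(C)o1 | intermediate
14 | methyl 3β-(tert-butyldimethylsilyloxy)-5α,8α-epoxydrim-6-en-11-oate | COC(=O)[C@@H]1[C@@]2(C)CC[C@H](O[Si](C)(C)C(C)(C)C)C(C)(C)[C@]23C=C[C@@]1(C)O3 | intermediate
15 | 3β-(tert-butyldimethylsilyloxy)-5α,8α-epoxydrim-6-en-11-ol | OC[C@@H]1[C@@]2(C)CC[C@H](O[Si](C)(C)C(C)(C)C)C(C)(C)[C@]23C=C[C@@]1(C)O3 | intermediate
16 | 3β-(tert-butyldimethylsilyloxy)drim-5-ene-8α,11-diol | OC[C@@H]1[C@@]2(C)CC[C@H](O[Si](C)(C)C(C)(C)C)C(C)(C)C2=CC[C@@]1(C)O | intermediate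
17 | 3β-(tert-butyldimethylsilyloxy)-5α-drimane-8α,11-diol | OC[C@@H]1[C@@]2(C)CC[C@H](O[Si](C)(C)C(C)(C)C)C(C)(C)[C@@H]2CC[C@@]1(C)O | intermediate
18 | 3β-(tert-butyldimethylsilyloxy)-11-(phenylsulfanyl)-5α-driman-8α-ol | c3ccccc3SC[C@@H]1[C@@]2(C)CC[C@H](O[Si](C)(C)C(C)(C)C)C(C)(C)[C@@H]2CC[C@@]1(C)O | intermediate
19 | 3β-(tert-butyldimethylsilyloxy)-11-(phenylsulfonyl)-5α-driman-8α-ol | O=S(=O)(c3ccccc3)C[C@@H]1[C@@]2(C)CC[C@H](O[Si](C)(C)C(C)(C)C)C(C)(C)[C@@H]2CC[C@@]1(C)O | intermediate
20 | (2E,6E)-1-bromo-3,7,11-trimethyldodeca-2,6,10-triene ((2E,6E)-farnesyl bromide) | CC(C)=CCC/C(C)=C/CC/C(C)=C/CBr | starting material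
21 | dilithio derivative of 19 (C11 carbanion, C8 alkoxide) | [Li+].[Li+].O=S(=O)(c3ccccc3)[CH-][C@@H]1[C@@]2(C)CC[C@H](O[Si](C)(C)C(C)(C)C)C(C)(C)[C@@H]2CC[C@@]1(C)[O-] | intermediate (not isolated)
22 | 3β-(tert-butyldimethylsilyloxy)-11-[(2E,6E)-farnesyl]-11-(phenylsulfonyl)-5α-driman-8α-ol (C11 epimers) | CC(C)=CCC/C(C)=C/CC/C(C)=C/CC(S(=O)(=O)c3ccccc3)[C@@H]1[C@@]2(C)CC[C@H](O[Si](C)(C)C(C)(C)C)C(C)(C)[C@@H]2CC[C@@]1(C)O | intermediate
23 | 3β-(tert-butyldimethylsilyloxy)-11-[(2E,6E)-farnesyl]-5α-driman-8α-ol | CC(C)=CCC/C(C)=C/CC/C(C)=C/CC[C@@H]1[C@@]2(C)CC[C@H](O[Si](C)(C)C(C)(C)C)C(C)(C)[C@@H]2CC[C@@]1(C)O | intermediate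
24 | 11-[(2E,6E)-farnesyl]-5α-drimane-3β,8α-diol | CC(C)=CCC/C(C)=C/CC/C(C)=C/CC[C@@H]1[C@@]2(C)CC[C@H](O)C(C)(C)[C@@H]2CC[C@@]1(C)O | intermediate
25 | 8α-hydroxy-11-[(2E,6E)-farnesyl]-5α-driman-3-one, (5R,8R,9R,10S) (CNP0158964.2) | CC(C)=CCC/C(C)=C/CC/C(C)=C/CC[C@@H]1[C@@]2(C)CCC(=O)C(C)(C)[C@@H]2CC[C@@]1(C)O | target

## Step count and least certain steps

Total: 18 steps. Longest linear sequence: 18 steps (from 1 and 2 to 25); 6 and 20 enter as commercial reagents.

**Step 9 (key step).** The equilibrium may lie on the side of the open chain, because the adduct holds three adjacent fully substituted carbons and furan cycloadditions revert easily. The activated enoate may instead be attacked by a furan β-carbon in a conjugate addition. The adduct may ring-open by loss of the C8 oxygen if the mixture warms. Discrimination between the two faces by the C3 silyloxy group may be only moderate.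
Fallback, from 13 back to 15: the ester of 13 is reduced with i-Bu2AlH to the allylic alcohol (2E,6S)-6-(tert-butyldimethylsilyloxy)-3,7-dimethyl-7-(5-methylfuran-2-yl)oct-2-en-1-ol F1, and this is oxidised with MnO2 to the enal (2E,6S)-6-(tert-butyldimethylsilyloxy)-3,7-dimethyl-7-(5-methylfuran-2-yl)oct-2-enal F2. The enal is a stronger acceptor and is cyclised with Me2AlCl at −78 °C to the aldehyde adduct 3β-(tert-butyldimethylsilyloxy)-5α,8α-epoxydrim-6-en-11-al F3. This is not isolated; i-Bu2AlH is added to the cold mixture so that the adduct is reduced at once, which withdraws it from the equilibrium and gives 15.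

**Step 11.** Cleavage may occur at the C8–O bond instead of C5–O, which would leave the oxygen on C5. The allyl anion may be protonated at C5 instead of C7. Prolonged exposure may reduce the alkene.
Fallback, from 14 back to 16: a cationic opening is used in place of electron transfer. Ester 14 is treated with Et3SiH and BF3·OEt2 in CH2Cl2 at −78 °C. The ester on C9 disfavours positive charge at C8, so ionisation should occur at C5–O, and hydride should be taken up at the less hindered C7 to give methyl 3β-(tert-butyldimethylsilyloxy)-8α-hydroxydrim-5-en-11-oate F4. Reduction of F4 with LiAlH4 in THF at 0 °C gives 16.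

**Step 12.** Hydrogen-atom transfer to the alkene, which is flanked by two quaternary carbons, may be slow, and delivery of the second hydrogen to the C5 radical may not be fully selective for the α face.
Fallback, from 16 directly to 17: heterogeneous hydrogenation (H2 under pressure, PtO2, EtOAc with a little AcOH). Here the face is chosen by adsorption on the catalyst surface, which the three axial β-methyl groups should confine to the α side. This fallback makes no new compound (F0).

**Step 15.** Deprotonation or alkylation at the hindered C11 may be incomplete, the dianion may aggregate and react sluggishly, and some alkylation may occur at the C8 alkoxide.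
Fallback, from 19 back to 22: the tertiary alcohol is first silylated (TMSOTf, 2,6-lutidine) to 3β-(tert-butyldimethylsilyloxy)-11-(phenylsulfonyl)-8α-(trimethylsilyloxy)-5α-drimane F5. Its monoanion (n-BuLi, THF–DMPU, −78 °C) is alkylated with 20 to give 3β-(tert-butyldimethylsilyloxy)-11-[(2E,6E)-farnesyl]-11-(phenylsulfonyl)-8α-(trimethylsilyloxy)-5α-drimane F6. Selective removal of the trimethylsilyl group (K2CO3, MeOH) returns 22.

## Further compounds

F1 | step 9 | (2E,6S)-6-(tert-butyldimethylsilyloxy)-3,7-dimethyl-7-(5-methylfuran-2-yl)oct-2-en-1-ol | OC/C=C(\C)CC[C@H](O[Si](C)(C)C(C)(C)C)C(C)(C)c1ccc(C)o1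
F2 | step 9 | (2E,6S)-6-(tert-butyldimethylsilyloxy)-3,7-dimethyl-7-(5-methylfuran-2-yl)oct-2-enal | O=C/C=C(\C)CC[C@H](O[Si](C)(C)C(C)(C)C)C(C)(C)c1ccc(C)o1
F3 | step 9 | 3β-(tert-butyldimethylsilyloxy)-5α,8α-epoxydrim-6-en-11-al | O=C[C@@H]1[C@@]2(C)CC[C@H](O[Si](C)(C)C(C)(C)C)C(C)(C)[C@]23C=C[C@@]1(C)O3
F4 | step 11 | methyl 3β-(tert-butyldimethylsilyloxy)-8α-hydroxydrim-5-en-11-oate | COC(=O)[C@@H]1[C@@]2(C)CC[C@H](O[Si](C)(C)C(C)(C)C)C(C)(C)C2=CC[C@@]1(C)O
F0 | step 12 | none | none
F5 | step 15 | 3β-(tert-butyldimethylsilyloxy)-11-(phenylsulfonyl)-8α-(trimethylsilyloxy)-5α-drimane | O=S(=O)(c3ccccc3)C[C@@H]1[C@@]2(C)CC[C@H](O[Si](C)(C)C(C)(C)C)C(C)(C)[C@@H]2CC[C@@]1(C)O[Si](C)(C)C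
F6 | step 15 | 3β-(tert-butyldimethylsilyloxy)-11-[(2E,6E)-farnesyl]-11-(phenylsulfonyl)-8α-(trimethylsilyloxy)-5α-drimane (C11 epimers) | CC(C)=CCC/C(C)=C/CC/C(C)=C/CC(S(=O)(=O)c3ccccc3)[C@@H]1[C@@]2(C)CC[C@H](O[Si](C)(C)C(C)(C)C)C(C)(C)[C@@H]2CC[C@@]1(C)O[Si](C)(C)C
A1 | alternative 1 | bicyclic 4-en-3-one: 4,8β,10β-trimethyl-8α-(triethylsilyloxy)-9β-vinyl decal-4-en-3-one (labdane numbering) | C=C[C@@H]1[C@@]2(C)CCC(=O)C(C)=C2CC[C@@]1(C)O[Si](CC)(CC)CC
A2 | alternative 1 | ring B ketone: 2,4-dimethyl-4-(triethylsilyloxy)-3-vinylcyclohexan-1-one (C8 and C9 as in A1, C10 epimerisable) | C=C[C@@H]1C(C)C(=O)CC[C@@]1(C)O[Si](CC)(CC)CC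
A3 | alternative 1 | pent-1-en-3-one | CCC(=O)C=C
A4 | alternative 2 | methyl 3β-(tert-butyldimethylsilyloxy)-8α-hydroxy-13,14,15,16-tetranorlabdan-12-oate | COC(=O)C[C@@H]1[C@@]2(C)CC[C@H](O[Si](C)(C)C(C)(C)C)C(C)(C)[C@@H]2CCC[C@@]1(C)O
A5 | alternative 2 | ring A keto enoate: methyl (E)-3-[4-(tert-butyldimethylsilyloxy)-1,3,3-trimethyl-2-(3-oxobutyl)cyclohexyl]prop-2-enoate (C3, C5, C10 as in the target) | COC(=O)/C=C/[C@@]1(C)CC[C@H](O[Si](C)(C)C(C)(C)C)C(C)(C)[C@@H]1CCC(C)=O
A6 | alternative 3 | methyl 3β-(tert-butyldimethylsilyloxy)drima-5,8-dien-11-oate | COC(=O)C1=C(C)CC=C2C(C)(C)[C@@H](O[Si](C)(C)C(C)(C)C)CC[C@]12C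
A7 | alternative 3 | ring A diene: tert-butyl{[(1S)-2,2,4-trimethyl-3-vinylcyclohex-3-en-1-yl]oxy}dimethylsilane | C=CC1=C(C)CC[C@H](O[Si](C)(C)C(C)(C)C)C1(C)C
A8 | alternative 3 | methyl but-2-ynoate | CC#CC(=O)OC
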